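Assumption: the SMILES has no stereodescriptor and the target has no stereocentre. The hindered aryl–naphthoquinone axis is not defined, so the compound is made as drawn without control of that axis (racemic if the axis is configurationally stable).

## Retrosynthetic overview
1. Target 6 ⇒ (add back 4 H) trans-7,8-dihydronaphthalene-1,4-diol 4, the tautomer of cycloadduct 3. Aromatisation of ring B is the last event.
2. 3 ⇒ retro-[4+2] across C6–C7 (lignan 8–8′) and C8–C8a (lignan 7′–6). These are the two bonds that join two asarone units in the presumed biogenesis. The 4π partner is propenylquinone 2 and the 2π partner is α-asarone 1.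
3. 2 ⇒ 1 by oxidative demethylation. The quinone level is placed on one monomer before coupling, so two trimethoxyarene rings never have to be told apart late in the route.
4. Ring order: quinone ring A and pendant aryl ring C both come ready-made from 1. Carbocycle B is the only ring formed (step 2).

## Route

Step 1
Reactants: 1 α-asarone [(E)-1,2,4-trimethoxy-5-(prop-1-en-1-yl)benzene]
Product: 2 2-methoxy-5-[(E)-prop-1-en-1-yl]cyclohexa-2,5-diene-1,4-dione
Conditions: (NH4)2Ce(NO3)6 (2.5 equiv), MeCN/H2O 2:1, −5 °C, 1 in MeCN added dropwise into the oxidant (inverse addition), 15 min; CH2Cl2 extraction, short silica plug, used at once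
Reagents that add atoms: water, O
Why: Oxidative demethylation of a 1,4-dimethoxyarene by tetravalent cerium: two one-electron oxidations with ipso attack of water at C2 and C5 of 1 expel two methanol and give the para-quinone while the C4 methoxy group stays as a vinylogous ester, the same reaction type that turns 2,5-dimethoxystyrenes into vinylquinones, and slow addition of 1 into excess cold oxidant keeps unoxidised 1 scarce so that radical-cation dimerisation and side-chain attack are held back; no stereocentre is formed and the E alkene is retained.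

Step 2
Reactants: 2 2-methoxy-5-[(E)-prop-1-en-1-yl]cyclohexa-2,5-diene-1,4-dione (1.2 equiv); 1 α-asarone (1.0 equiv)
Product: 6 2-methoxy-6,7-dimethyl-8-(2,4,5-trimethoxyphenyl)naphthalene-1,4-dione, via cycloadduct 3 (not isolated), via dihydronaphthalenediol 4 (not isolated), via dihydronaphthoquinone 5 (not isolated)
Conditions: (CF3)2CHOH/CH2Cl2 1:3, 2,6-di-tert-butylpyridine (10 mol %), Ar, dark, 0 °C → rt, 16 h; evaporate; DDQ (2.3 equiv), PhMe, 60 °C, 3 h
Reagents that add atoms: none
Why: Proposed new method: an inverse-electron-demand vinylquinone Diels–Alder reaction in which 2 is the 4π partner (C6=C5–CH=CHMe, conjugated in line with the C1 carbonyl, the one not damped by the methoxy group) and the electron-rich alkene of 1 is the 2π partner, so the nucleophilic β-carbon of 1 bonds to the propenyl terminus of 2 (8–8′ bond) and the aryl-stabilised benzylic carbon closes onto quinone C6 (7′–6 bond), a concerted-asynchronous or zwitterionic path that hydrogen bonding from (CF3)2CHOH accelerates while the hindered base stops acid-catalysed indane dimerisation of 1; suprafacial addition to the E alkene sets Me-7 and aryl-8 trans and an aryl-endo approach sets C6 and C8a, all centres being racemic and erased when 3 enolises to 4 and DDQ removes four hydrogens (hydroquinone oxidation to 5, then hydride abstraction at the doubly activated C8–H and loss of H-7); the closest known reaction types are vinylquinone Diels–Alder reactions with enol ethers and styrenes, Lewis-acid-promoted additions of propenylarenes to 2-methoxy-1,4-benzoquinones, and DDQ aromatisation of dihydronaphthalenes.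

## Compound list
1 | α-asarone, (E)-1,2,4-trimethoxy-5-(prop-1-en-1-yl)benzene | C/C=C/c1cc(OC)c(OC)cc1OC | starting material
2 | 2-methoxy-5-[(E)-prop-1-en-1-yl]cyclohexa-2,5-diene-1,4-dione | C/C=C/C1=CC(=O)C(OC)=CC1=O | intermediate
3 | rac-(6S,7S,8R,8aR)-2-methoxy-6,7-dimethyl-8-(2,4,5-trimethoxyphenyl)-6,7,8,8a-tetrahydronaphthalene-1,4-dione (aryl-endo cycloadduct, one enantiomer drawn; other C6/C8a epimers converge) | COC1=CC(=O)C2=C[C@@H](C)[C@H](C)[C@@H](c3cc(OC)c(OC)cc3OC)[C@H]2C1=O | intermediate (not isolated)
4 | rac-(7R,8S)-2-methoxy-6,7-dimethyl-8-(2,4,5-trimethoxyphenyl)-7,8-dihydronaphthalene-1,4-diol (7,8-trans) | COc1cc(O)c2C=C(C)[C@H](C)[C@@H](c3cc(OC)c(OC)cc3OC)c2c1O | intermediate (not isolated)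
5 | rac-(7R,8S)-2-methoxy-6,7-dimethyl-8-(2,4,5-trimethoxyphenyl)-7,8-dihydronaphthalene-1,4-dione (7,8-trans) | COC1=CC(=O)C2=C([C@H](c3cc(OC)c(OC)cc3OC)[C@@H](C)C(C)=C2)C1=O | intermediate (not isolated)
6 | 2-methoxy-6,7-dimethyl-8-(2,4,5-trimethoxyphenyl)naphthalene-1,4-dione | COC1=CC(=O)c2cc(C)c(C)c(-c3cc(OC)c(OC)cc3OC)c2C1=O | target

## Summary
Total step count: 2. Longest linear sequence: 2 (1 → 2 → 6; 1 enters a second time in step 2).

The route has only two steps, so step 2 is ranked twice, once for each of its stages.

**(a) Step 2, cycloaddition stage.**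
- Risks: 1 may attack ring carbons C5 or C6 of 2, giving bicyclooctenedione or dihydrobenzofuran products. 2 may dimerise with itself, or nothing may happen.
- The fallback sets out from 1 and comes back at 6. It moves the oxidation to after ring formation.
- Two molecules of 1 are joined by one-electron oxidation: PhI(OCOCF3)2 (0.55 equiv per 1), 2,6-di-tert-butylpyridine, (CF3)2CHOH/CH2Cl2, −20 °C. This radical-cation [4+2] dehydrodimerisation gives rac-magnoshinin F1, the trans-1-aryl-2,3-dimethyl-5,7,8-trimethoxy-1,2-dihydronaphthalene.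
- DDQ (1.1 equiv) in PhMe aromatises it to 5,7,8-trimethoxy-2,3-dimethyl-1-(2,4,5-trimethoxyphenyl)naphthalene F2.
- (NH4)2Ce(NO3)6 (2.1 equiv) in MeCN/H2O at 0 °C then oxidises the more electron-rich trimethoxynaphthalene ring ahead of the pendant ring and gives 6.

**(b) Step 1.**
- Risks: side-chain oxidation to nitrate, diol or aldehyde, and radical-cation dimers, in place of ring oxidation.
- The fallback sets out from 1 and comes back at 2. It removes the alkene before the oxidation and restores it afterwards.
- H2 over Pd/C in EtOAc gives 1,2,4-trimethoxy-5-propylbenzene F3.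
- (NH4)2Ce(NO3)6 in MeCN/H2O gives 2-methoxy-5-propylcyclohexa-2,5-diene-1,4-dione F4, with no alkene at risk.
- NBS with catalytic (PhCO2)2 in refluxing PhCF3 brominates the quinone-activated methylene to give racemic 2-(1-bromopropyl)-5-methoxycyclohexa-2,5-diene-1,4-dione F5.
- Et3N in CH2Cl2 at 0 °C eliminates to the conjugated E alkene 2.

**(c) Step 2, dehydrogenation stage.**
- Risks: DDQ may stop at 5, form adducts, or oxidise the pendant trimethoxyphenyl ring.
- The fallback sets out from 4 and comes back at 6. Step 2 is stopped before the oxidant is added and 4 is isolated under argon. Hydride abstraction is replaced by tautomerisation and autoxidation.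
- Ag2O in CH2Cl2 gives 5.
- Catalytic Et3N in CH2Cl2/MeOH moves H-8 and H-7 to the carbonyl oxygens in two prototropic shifts and gives 2-methoxy-6,7-dimethyl-8-(2,4,5-trimethoxyphenyl)naphthalene-1,4-diol F6.
- Stirring under air oxidises F6 to 6.

## Further compounds
F1 | step 2 | rac-magnoshinin, rac-(1S,2R)-5,7,8-trimethoxy-2,3-dimethyl-1-(2,4,5-trimethoxyphenyl)-1,2-dihydronaphthalene | COc1cc(OC)c2C=C(C)[C@H](C)[C@@H](c3cc(OC)c(OC)cc3OC)c2c1OC
F2 | step 2 | 5,7,8-trimethoxy-2,3-dimethyl-1-(2,4,5-trimethoxyphenyl)naphthalene | COc1cc(OC)c2cc(C)c(C)c(-c3cc(OC)c(OC)cc3OC)c2c1OC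
F3 | step 1 | 1,2,4-trimethoxy-5-propylbenzene | CCCc1cc(OC)c(OC)cc1OC
F4 | step 1 | 2-methoxy-5-propylcyclohexa-2,5-diene-1,4-dione | CCCC1=CC(=O)C(OC)=CC1=O
F5 | step 1 | 2-(1-bromopropyl)-5-methoxycyclohexa-2,5-diene-1,4-dione (racemic) | CCC(Br)C1=CC(=O)C(OC)=CC1=O
F6 | step 2 | 2-methoxy-6,7-dimethyl-8-(2,4,5-trimethoxyphenyl)naphthalene-1,4-diol | COc1cc(O)c2cc(C)c(C)c(-c3cc(OC)c(OC)cc3OC)c2c1O
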